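## The problem

The target **17** is a tricin-type flavone. Rings A and C form a 5,7-dihydroxychromen-4-one, and ring B is a 3',5'-dimethoxy-4'-oxyphenyl group at C2. The 4'-oxygen of ring B is bonded to C8'' of a 1-(4-hydroxyphenyl)propane-1,3-diol. The two halves meet only through this alkyl aryl ether, which is crowded on the arene side by two ortho methoxy groups and on the alkyl side by two oxygen-bearing carbons.

The only stereocentres are C7'' (R, a secondary benzylic alcohol) and C8'' (S, the ether carbon). They are adjacent on an open chain in the erythro relationship. No ring relays information between them, so either one directs the other through an acyclic transition state or one external agent sets both.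

Several groups will not survive rough treatment:
- The C7'' carbinol is para to an oxygen on its arene. It ionises under acid and, as the free phenol, forms a quinone methide under base or heat; either path epimerises C7'' or cleaves the chain.
- Ring C opens in strong hydroxide, and its C2=C3 bond can be hydrogenated.
- The free phenols are easily oxidised.

The feature that opens the problem is the position of C8'' between C7'' and C9'', both oxygenated. If C7'' is a ketone and C9'' an ester, the C8''–H is doubly activated and labile. The stereodyad then shrinks to one freely epimerising centre beside a prochiral carbonyl, which is the substrate pattern of a dynamic reductive kinetic resolution.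

## Retrosynthesis

**Protecting groups (17 ⇐ 16 ⇐ 15).** The last bonds made free are the three benzyl–oxygen bonds of **16**, and before them the two acetal C–O bonds of **15**. Benzyl on all three phenols allows one neutral hydrogenolysis at the end. The acetonide on the 7'',9''-diol keeps the benzylic alcohol away from palladium oxidants. The acetonide is removed first, while the 4''-oxygen is still a benzyl ether, so that the acid step cannot pass through a quinone methide.

**Ring B to ring C (15 ⇐ 10 + 14).** The C2–C1' bond is cut, giving the arylboronate **10** and 5,7-bis(benzyloxy)chromone **14**. The neighbouring cuts run through ring C itself (a chalcone, or a 1,3-diketone closed onto the ring A phenol). They would carry the chiral fragment through hot iodine or acid and lengthen the linear sequence by one step. The chosen cut keeps ring C intact and makes the route convergent. The forward reaction must arylate C2 and not C3, and must give back the C2=C3 double bond.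

**Functional group changes (10 ⇐ 9 ⇐ 8 ⇐ 7).** Boron is exchanged for bromine, the acetonide is opened to the diol **8**, and C9'' is raised from alcohol to ethyl ester. No skeletal bond is cut. These changes bring the molecule to the hydroxy ester **7**, where C9'' is at the acid level and the next cut becomes possible. The forward steps must leave the aryl bromide and the two stereocentres untouched.

**The stereodyad (7 ⇐ 6).** The C7''–H bond is removed, which gives the racemic α-aryloxy β-keto ester **6**. Both stereocentres disappear in one operation: C7'' becomes a carbonyl and C8'' a centre that racemises by enolisation. Cutting C7''–C8'' or C8''–C9'' instead would need a stereocontrolled C–C bond formation and would still leave the hindered ether to be made. The forward step asks for a ketoreductase that accepts only the (R)-enantiomer of **6** and delivers hydride to the Si face of the ketone, while racemisation keeps pace.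

**The aryl ether (6 ⇐ 4 + 5).** The C8''–O bond is cut to the diazo keto ester **4** and 4-bromo-2,6-dimethoxyphenol **5**. At this stage C8'' has no configuration to lose, so the crowded ether can be made by carbenoid insertion into the phenol O–H rather than by SN2 at a hindered secondary stereocentre. Bromine is the placeholder for ring C: it is inert to the carbenoid, the enzyme and LiBH4. An aldehyde in its place would be reduced by the ketoreductase.

**The three-carbon chain (4 ⇐ 3 ⇐ 1 + 2).** Diazo transfer leads back to the β-keto ester **3**, and the C8''–C9'' bond is cut by a Claisen disconnection to 4'-(benzyloxy)acetophenone **1** and diethyl carbonate **2**. Both are commodity chemicals, and the benzyl ether is the one that leaves in the final step.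

**The chromone (14 ⇐ 12 ⇐ 11).** The O1–C2 bond and the C2 carbon are removed, leading to the ortho-hydroxyacetophenone **12** and a formamide acetal as the one-carbon unit. Compound **12** comes from 2',4',6'-trihydroxyacetophenone **11** by benzylation of the two hydroxyls that are not locked in the hydrogen bond to the ketone.

## Roads not taken

**Alternative 1:** Ring C is cut through C8a–O1, C4a–C4 and O1–C2 together.
- Forward step: fluoride releases an aryne from the silyl triflate **A1**. The carboxylate of the arylpropiolic acid **A2** adds through oxygen, the aryl anion takes over the acyl group, and the 2-hydroxyaryl ynone closes by 6-endo-dig oxa-Michael addition. The product **A3** is identical with **15**.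
- Merits: three bonds and ring C in one flask, with no transition metal. The regiochemistry is electronically right: oxygen adds to the aryne carbon remote from the flanking benzyloxy group, which gives the 5,7 pattern.
- Where it is better: the chiral fragment enters as the limiting acid, whereas an oxidative boron-Heck coupling usually wants the boron partner in excess. The chosen plan answers this by running the cheap chromone **14** in excess.
- Weak points: the acyl shift must occur onto a carbon ortho to a benzyloxy group, and plain O-arylation to the aryl ester competes. 5-exo closure to an aurone competes with 6-endo closure. **A1** needs about four steps of its own and **A2** two or three from **9**, against two steps for **14** and one for **10**.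
- Comparison: this road does not touch the stereochemical problem and would still depend on step 4. It is a longer end game, not a different solution.

**Alternative 2:** The C7''–C8'' bond is cut.
- Forward step: an alkyllithium base deprotonates the benzylic position of the 4-silyloxybenzyl ether **A4**. The carbanion rearranges by a [2,3]-Wittig shift through a five-membered transition state. C7''–C8'' forms while the C–O bond at the (R)-carbinol carbon breaks. The E enol ether and the R centre are translated into the (1R,2S) pair of **A5**, with an (E)-propenyl group as the future C9''.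
- Merits: a C–C bond and both stereocentres come from one cheap stereocentre through a well-understood sigmatropic transition state, with no enzyme to find. In predictability from first principles this road is the stronger one.
- Weak points:
  - **A4** is an aryl enol ether of a chiral allylic alcohol with a di-ortho-substituted aryl group, and it needs several steps with uncertain geometry control.
  - The electron-rich benzylic position is poorly acidic, while the enol ether α-hydrogen and the arene positions next to methoxy can also be lithiated.
  - A [1,2]-shift competes, and E allylic benzyl ethers usually give only moderate anti selectivity.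
  - The propenyl group then costs an oxidative cleavage and a reduction, discarding two carbons. The dioxolane on ring B must still be grown into the flavone through a chalcone in about four more steps.
- Comparison: against its predictability the chosen plan sets a three-step racemic precursor, one catalytic step for both centres, and a chain that already has the right carbon count.

**Alternative 3:** The C8''–C9'' bond is cut.
- Forward step: (benzyloxy)methyllithium **A7**, made by tin–lithium exchange, adds to the aldehyde **A6** under Felkin–Anh control by the bulky silyloxy group. The anti adduct **A8** has C8'' as a free secondary alcohol.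
- Merits: shelf reagents, substrate control, and three differently protected oxygens. This flexibility for late variation of ring B is better than in the chosen plan, which commits the ring B oxygen in step 3.
- Weak points:
  - **A6** is an α-aryl α-oxy aldehyde with an electron-rich arene and racemises easily by enolisation.
  - Organolithium additions to such aldehydes are only moderately Felkin-selective, and the tin is stoichiometric.
  - Most seriously, the C8''–O–aryl bond remains to be made with retention on a hindered secondary alcohol and a di-ortho-methoxy arene. That needs an SNAr reaction on a barely activated fluoroarene or a metal-catalysed etherification of two hindered partners. A Mitsunobu reaction would invert and so demand the other C8'' epimer.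
- Comparison: the chosen plan makes this bond in step 3 at a doubly activated carbon that has no configuration to lose. This outweighs the flexibility of **A8**.

Key step: step 4

Assumption: the ketoreductase of step 4 is taken from a screening panel or an engineered variant, and the step is written for the variant that delivers (2R,3R)-**7**. The erythro (7''R,8''S) diol corresponds to the anti (2R,3R) hydroxy ester; the C8'' descriptor changes on ester reduction only through CIP ranking.

## Route

Step 1
Reactants: 1 4'-(benzyloxy)acetophenone; 2 diethyl carbonate
Product: 3 ethyl 3-[4-(benzyloxy)phenyl]-3-oxopropanoate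
Conditions: NaH (2.5 equiv), (EtO)2CO (3 equiv), THF, reflux; then aq. HCl
Reagents that add atoms: none
Why: Crossed Claisen condensation: the sodium enolate of the ketone is C-acylated by the non-enolisable carbonate, and deprotonation of the β-keto ester drives the reaction. The benzyl ether is inert to these conditions.

Step 2
Reactants: 3 ethyl 3-[4-(benzyloxy)phenyl]-3-oxopropanoate
Product: 4 ethyl 3-[4-(benzyloxy)phenyl]-2-diazo-3-oxopropanoate
Conditions: 4-acetamidobenzenesulfonyl azide, Et3N, MeCN, 0 °C to rt
Reagents that add atoms: 4-acetamidobenzenesulfonyl azide, CC(=O)Nc1ccc(cc1)S(=O)(=O)N=[N+]=[N-]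
Why: Regitz diazo transfer to an active methylene group. The acceptor/acceptor diazo compound is stable enough to purify and store.

Step 3
Reactants: 4 ethyl 3-[4-(benzyloxy)phenyl]-2-diazo-3-oxopropanoate; 5 4-bromo-2,6-dimethoxyphenol
Product: 6 racemic ethyl 3-[4-(benzyloxy)phenyl]-2-(4-bromo-2,6-dimethoxyphenoxy)-3-oxopropanoate
Conditions: Rh2(OAc)4 (2 mol %), toluene, 80 °C, slow addition of 4 to 5 (1.3 equiv)
Reagents that add atoms: none
Why: Dirhodium-carbenoid O–H insertion: the electrophilic carbenoid is attacked by the phenol oxygen and a 1,2-proton shift gives the aryl ether, so the crowded C8''–O bond forms without an SN2 step. The product is racemic, which is what step 4 requires, and the aryl bromide and benzyl ether do not react with the carbenoid.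

Step 4
Reactants: 6 racemic ethyl 3-[4-(benzyloxy)phenyl]-2-(4-bromo-2,6-dimethoxyphenoxy)-3-oxopropanoate
Product: 7 ethyl (2R,3R)-3-[4-(benzyloxy)phenyl]-2-(4-bromo-2,6-dimethoxyphenoxy)-3-hydroxypropanoate
Conditions: ketoreductase (variant selected for the (2R,3R) product), NADP+ (cat.), i-PrOH–DMSO–0.1 M potassium phosphate pH 7.5 (1:1:8), MgSO4 (1 mM), 30 °C
Reagents that add atoms: none
Why: The C8''–H of 6 lies between the aryl ketone and the ester and also carries the aryloxy group, so in phosphate buffer the two enantiomers should interconvert through the enol or enolate faster than either is reduced. The enzyme binds the (R)-enantiomer productively and passes the C4 hydride of NADPH to the Si face of the C7'' carbonyl while an active-site acid (tyrosine in the short-chain reductases) protonates the oxygen; the NADP+ formed is reduced again by the same enzyme at the expense of isopropanol, which leaves as acetone. The closest known reaction type is the ketoreductase-catalysed dynamic reductive kinetic resolution of α-substituted β-keto esters, aryl ketones included; a second lead is the family of NAD-dependent Cα-dehydrogenases of bacterial β-aryl ether catabolism, which act on this same aryl–CH(OH)–CH(OAr) motif. No ring closes. C7'' (R) is set by the carbonyl face that the enzyme presents to the cofactor; C8'' (R in the ester, the later 8''S) is set by which enantiomer of 6 the pocket accepts, the other being returned by racemisation. The step needs anti (erythro) diastereoselectivity, enantioselectivity and a racemisation that keeps pace: the first two are properties of the enzyme, to be chosen among reductases with two large binding pockets, and the third rests on the acidity of the C8''–H. The product should be configurationally stable because the hydroxy ester no longer enolises at this pH.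

Step 5
Reactants: 7 ethyl (2R,3R)-3-[4-(benzyloxy)phenyl]-2-(4-bromo-2,6-dimethoxyphenoxy)-3-hydroxypropanoate
Product: 8 (1R,2S)-1-[4-(benzyloxy)phenyl]-2-(4-bromo-2,6-dimethoxyphenoxy)propane-1,3-diol
Conditions: LiBH4, THF, 0 °C to rt; then aq. NH4Cl
Reagents that add atoms: none
Why: Ester reduction by LiBH4, assisted by lithium chelation to the neighbouring hydroxyl; the aryl bromide and benzyl ether are not touched. No stereocentre is formed or broken; the C8'' descriptor becomes S only because CH2OH ranks below C7''.

Step 6
Reactants: 8 (1R,2S)-1-[4-(benzyloxy)phenyl]-2-(4-bromo-2,6-dimethoxyphenoxy)propane-1,3-diol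
Product: 9 (4R,5S)-4-[4-(benzyloxy)phenyl]-5-(4-bromo-2,6-dimethoxyphenoxy)-2,2-dimethyl-1,3-dioxane
Conditions: Me2C(OMe)2, PPTS (cat.), acetone, rt
Reagents that add atoms: 2,2-dimethoxypropane, COC(C)(C)OC
Why: Acid-catalysed transacetalisation closes the six-membered 1,3-dioxane, and the weak acid PPTS should not ionise the benzylic C7''–O bond. The acetonide shields the benzylic alcohol from the palladium oxidant of step 10, and its H4–H5 coupling constant allows a check of the erythro configuration.

Step 7
Reactants: 9 (4R,5S)-4-[4-(benzyloxy)phenyl]-5-(4-bromo-2,6-dimethoxyphenoxy)-2,2-dimethyl-1,3-dioxane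
Product: 10 2-(4-{[(4R,5S)-4-[4-(benzyloxy)phenyl]-2,2-dimethyl-1,3-dioxan-5-yl]oxy}-3,5-dimethoxyphenyl)-4,4,5,5-tetramethyl-1,3,2-dioxaborolane
Conditions: B2pin2, PdCl2(dppf)·CH2Cl2 (5 mol %), KOAc, 1,4-dioxane, 90 °C
Reagents that add atoms: bis(pinacolato)diboron, CC1(C)OB(OC1(C)C)B1OC(C)(C)C(C)(C)O1
Why: Miyaura borylation: zerovalent palladium inserts into the C–Br bond, acetate-assisted transmetalation with the diboron follows, and reductive elimination gives the aryl boronate. The bromide has no ortho substituent, and the weak base KOAc suppresses Suzuki homocoupling.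

Step 8
Reactants: 11 2',4',6'-trihydroxyacetophenone
Product: 12 1-[2,4-bis(benzyloxy)-6-hydroxyphenyl]ethan-1-one
Conditions: BnBr (2.05 equiv), K2CO3 (2.2 equiv), acetone, reflux
Reagents that add atoms: benzyl bromide, BrCc1ccccc1
Why: Williamson etherification: the para hydroxyl and one ortho hydroxyl are alkylated, while the remaining ortho hydroxyl is held in a hydrogen bond to the ketone and reacts last. Limiting the benzyl bromide to two equivalents should stop the reaction at the diether.

Step 9
Reactants: 12 1-[2,4-bis(benzyloxy)-6-hydroxyphenyl]ethan-1-one
Product: 14 5,7-bis(benzyloxy)-4H-chromen-4-one, via enaminone 13 (not isolated)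
Conditions: Me2NCH(OMe)2, toluene, 100 °C; then conc. HCl, CH2Cl2, rt
Reagents that add atoms: N,N-dimethylformamide dimethyl acetal, COC(OC)N(C)C
Why: Condensation of the methyl ketone with the formamide acetal gives the enaminone; acid then promotes intramolecular addition of the phenol and loss of dimethylamine, the standard enaminone route to chromones. Aryl benzyl ethers tolerate brief treatment with HCl at room temperature.

Step 10
Reactants: 10 2-(4-{[(4R,5S)-4-[4-(benzyloxy)phenyl]-2,2-dimethyl-1,3-dioxan-5-yl]oxy}-3,5-dimethoxyphenyl)-4,4,5,5-tetramethyl-1,3,2-dioxaborolane; 14 5,7-bis(benzyloxy)-4H-chromen-4-one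
Product: 15 5,7-bis(benzyloxy)-2-(4-{[(4R,5S)-4-[4-(benzyloxy)phenyl]-2,2-dimethyl-1,3-dioxan-5-yl]oxy}-3,5-dimethoxyphenyl)-4H-chromen-4-one
Conditions: Pd(OCOCF3)2 (10 mol %), 5-nitro-1,10-phenanthroline (20 mol %), 14 (2 equiv), O2 (1 atm), DMSO, 100 °C
Reagents that add atoms: none
Why: Oxidative boron-Heck coupling: the aryl group is transferred from boron to divalent palladium and adds across C2=C3 with the aryl at C2, the β-carbon of the enone; the C3 palladium enolate then equilibrates so that syn β-hydride elimination restores the double bond, and O2 returns zerovalent palladium to the divalent state. The acetonide keeps the benzylic alcohol out of reach of aerobic palladium oxidation, and no stereocentre is involved.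

Step 11
Reactants: 15 5,7-bis(benzyloxy)-2-(4-{[(4R,5S)-4-[4-(benzyloxy)phenyl]-2,2-dimethyl-1,3-dioxan-5-yl]oxy}-3,5-dimethoxyphenyl)-4H-chromen-4-one
Product: 16 5,7-bis(benzyloxy)-2-(4-{[(1R,2S)-1-[4-(benzyloxy)phenyl]-1,3-dihydroxypropan-2-yl]oxy}-3,5-dimethoxyphenyl)-4H-chromen-4-one
Conditions: AcOH–THF–H2O (4:2:1), 45 °C
Reagents that add atoms: none
Why: Mild aqueous acid hydrolysis of the isopropylidene acetal. It is run while the 4''-oxygen is still a benzyl ether, so a quinone methide cannot form and the C7'' configuration should hold.

Step 12
Reactants: 16 5,7-bis(benzyloxy)-2-(4-{[(1R,2S)-1-[4-(benzyloxy)phenyl]-1,3-dihydroxypropan-2-yl]oxy}-3,5-dimethoxyphenyl)-4H-chromen-4-one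
Product: 17 (–)-(7''R,8''S)-4'',5,7-trihydroxy-3',5'-dimethoxy-4',8''-oxyflavonolignan-7'',9''-diol
Conditions: H2 (1 atm), 10% Pd/C, THF–MeOH (1:1), rt
Reagents that add atoms: none
Why: Catalytic hydrogenolysis of the three aryl benzyl ethers at neutral pH. These cleave much faster than the secondary benzylic C7''–OH bond or the conjugated C2=C3 bond is attacked, so the reaction is stopped after three equivalents of hydrogen.

## Compound list

1 | 4'-(benzyloxy)acetophenone | CC(=O)c1ccc(OCc2ccccc2)cc1 | starting material
2 | diethyl carbonate | CCOC(=O)OCC | starting material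
3 | ethyl 3-[4-(benzyloxy)phenyl]-3-oxopropanoate | CCOC(=O)CC(=O)c1ccc(OCc2ccccc2)cc1 | intermediate
4 | ethyl 3-[4-(benzyloxy)phenyl]-2-diazo-3-oxopropanoate | CCOC(=O)C(=[N+]=[N-])C(=O)c1ccc(OCc2ccccc2)cc1 | intermediate
5 | 4-bromo-2,6-dimethoxyphenol | COc1cc(Br)cc(OC)c1O | starting material
6 | racemic ethyl 3-[4-(benzyloxy)phenyl]-2-(4-bromo-2,6-dimethoxyphenoxy)-3-oxopropanoate | CCOC(=O)C(Oc1c(OC)cc(Br)cc1OC)C(=O)c1ccc(OCc2ccccc2)cc1 | intermediate
7 | ethyl (2R,3R)-3-[4-(benzyloxy)phenyl]-2-(4-bromo-2,6-dimethoxyphenoxy)-3-hydroxypropanoate | COc1cc(Br)cc(OC)c1O[C@@H](C(=O)OCC)[C@H](O)c1ccc(OCc2ccccc2)cc1 | intermediate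
8 | (1R,2S)-1-[4-(benzyloxy)phenyl]-2-(4-bromo-2,6-dimethoxyphenoxy)propane-1,3-diol | COc1cc(Br)cc(OC)c1O[C@@H](CO)[C@H](O)c1ccc(OCc2ccccc2)cc1 | intermediate
9 | (4R,5S)-4-[4-(benzyloxy)phenyl]-5-(4-bromo-2,6-dimethoxyphenoxy)-2,2-dimethyl-1,3-dioxane | COc1cc(Br)cc(OC)c1O[C@H]1COC(C)(C)O[C@@H]1c1ccc(OCc2ccccc2)cc1 | intermediate
10 | 2-(4-{[(4R,5S)-4-[4-(benzyloxy)phenyl]-2,2-dimethyl-1,3-dioxan-5-yl]oxy}-3,5-dimethoxyphenyl)-4,4,5,5-tetramethyl-1,3,2-dioxaborolane | COc1cc(B2OC(C)(C)C(C)(C)O2)cc(OC)c1O[C@H]1COC(C)(C)O[C@@H]1c1ccc(OCc2ccccc2)cc1 | intermediate
11 | 2',4',6'-trihydroxyacetophenone | CC(=O)c1c(O)cc(O)cc1O | starting material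
12 | 1-[2,4-bis(benzyloxy)-6-hydroxyphenyl]ethan-1-one | CC(=O)c1c(O)cc(OCc2ccccc2)cc1OCc1ccccc1 | intermediate
13 | (2E)-1-[2,4-bis(benzyloxy)-6-hydroxyphenyl]-3-(dimethylamino)prop-2-en-1-one | CN(C)/C=C/C(=O)c1c(O)cc(OCc2ccccc2)cc1OCc1ccccc1 | intermediate
14 | 5,7-bis(benzyloxy)-4H-chromen-4-one | O=c1ccoc2cc(OCc3ccccc3)cc(OCc3ccccc3)c12 | intermediate
15 | 5,7-bis(benzyloxy)-2-(4-{[(4R,5S)-4-[4-(benzyloxy)phenyl]-2,2-dimethyl-1,3-dioxan-5-yl]oxy}-3,5-dimethoxyphenyl)-4H-chromen-4-one | COc1cc(-c2cc(=O)c3c(OCc4ccccc4)cc(OCc4ccccc4)cc3o2)cc(OC)c1O[C@H]1COC(C)(C)O[C@@H]1c1ccc(OCc2ccccc2)cc1 | intermediate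
16 | 5,7-bis(benzyloxy)-2-(4-{[(1R,2S)-1-[4-(benzyloxy)phenyl]-1,3-dihydroxypropan-2-yl]oxy}-3,5-dimethoxyphenyl)-4H-chromen-4-one | COc1cc(-c2cc(=O)c3c(OCc4ccccc4)cc(OCc4ccccc4)cc3o2)cc(OC)c1O[C@@H](CO)[C@H](O)c1ccc(OCc2ccccc2)cc1 | intermediate
17 | (–)-(7''R,8''S)-4'',5,7-trihydroxy-3',5'-dimethoxy-4',8''-oxyflavonolignan-7'',9''-diol | COc1cc(-c2cc(=O)c3c(O)cc(O)cc3o2)cc(OC)c1O[C@@H](CO)[C@H](O)c1ccc(O)cc1 | target

## Step count and risks

Total: 12 steps. Longest linear sequence: 10 steps (steps 1–7, 10, 11, 12) from **1**; the chromone branch (steps 8 and 9) joins at step 10.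

**Step 4 (key step).**
- What may go wrong: no reductase in the panel accepts a ketone flanked by two large groups. Or reduction of the fitting enantiomer outruns racemisation, so that the enantiomeric excess falls as the substrate pool is depleted. Or the enzymes found give the threo pair or the mirror-image erythro pair.
- Fallback, from **6** back to **8**: the dynamic enzymatic reduction is replaced by substrate-controlled reduction and enzymatic kinetic resolution. Excess NaBH4 in EtOH–THF reduces ketone and ester of **6**. The erythro isomer, expected to predominate in hydride reductions of α-aryloxy aryl ketones of this kind, is separated from the threo isomer to give the racemic (1RS,2SR)-1-[4-(benzyloxy)phenyl]-2-(4-bromo-2,6-dimethoxyphenoxy)propane-1,3-diol F1. A lipase chosen to acylate the (1S,2R)-enantiomer (for example Burkholderia cepacia lipase with vinyl acetate in tert-butyl methyl ether) converts that enantiomer into (2R,3S)-3-[4-(benzyloxy)phenyl]-2-(4-bromo-2,6-dimethoxyphenoxy)-3-hydroxypropyl acetate F2. The unreacted diol is **8**, and the route continues at step 6. The price is at most half of the material.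

**Step 10.**
- What may go wrong: protodeboronation, oxidative homocoupling or hydroxylation of the electron-rich boronate may outrun carbopalladation. The palladium enolate may be protonated to the flavanone instead of eliminating. Acid traces at 100 °C may open the acetonide.
- Fallback, from **9** (with **12**) back to **15**: ring C is built on the chiral fragment by the classical chalcone route. Bromine–lithium exchange on **9** (n-BuLi, THF, –78 °C) and quenching with DMF should give 4-{[(4R,5S)-4-[4-(benzyloxy)phenyl]-2,2-dimethyl-1,3-dioxan-5-yl]oxy}-3,5-dimethoxybenzaldehyde F3. Claisen–Schmidt condensation with **12** (KOH, EtOH–THF, rt) gives (2E)-1-[2,4-bis(benzyloxy)-6-hydroxyphenyl]-3-(4-{[(4R,5S)-4-[4-(benzyloxy)phenyl]-2,2-dimethyl-1,3-dioxan-5-yl]oxy}-3,5-dimethoxyphenyl)prop-2-en-1-one F4. Oxidative cyclisation with catalytic iodine in DMSO at 110 °C closes ring C and returns to **15**. This costs one more linear step and exposes the acetonide to warm, weakly acidic conditions.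

**Step 3.**
- What may go wrong: the hydroxyl of **5** sits between two methoxy groups. The carbenoid may instead be lost to Wolff rearrangement, to attack on a methoxy oxygen or the arene, or to dimerisation before it reaches the crowded O–H.
- Fallback, from **3** back to **6**: the ether is made by substitution at the doubly activated carbon. Bromination of **3** with N-bromosuccinimide (cat. TsOH, CH2Cl2) gives racemic ethyl 3-[4-(benzyloxy)phenyl]-2-bromo-3-oxopropanoate F5. Alkylation of **5** with this bromide (K2CO3, acetone, rt), the usual way to β-aryl ether models, gives **6**.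

**Step 12.**
- What may go wrong: once the phenols are free, saturation of C2=C3 or hydrogenolysis of the benzylic C7''–O bond may set in before the last benzyl group has gone. Partly debenzylated material may also precipitate and stall.
- Fallback, from **15** back to **17**: a non-reductive debenzylation. BCl3 with pentamethylbenzene as cation scavenger (CH2Cl2, –78 °C) cleaves the three aryl benzyl ethers, and the acetonide falls in the same operation or in the mildly acidic aqueous work-up. This replaces steps 11 and 12 and forms no new isolated intermediate. The low temperature and the scavenger are there to keep the C7''–O bond from ionising.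

## Further compounds

F1 | step 4 | racemic (1RS,2SR)-1-[4-(benzyloxy)phenyl]-2-(4-bromo-2,6-dimethoxyphenoxy)propane-1,3-diol (both enantiomers written) | COc1cc(Br)cc(OC)c1O[C@@H](CO)[C@H](O)c1ccc(OCc2ccccc2)cc1.COc1cc(Br)cc(OC)c1O[C@H](CO)[C@@H](O)c1ccc(OCc2ccccc2)cc1
F2 | step 4 | (2R,3S)-3-[4-(benzyloxy)phenyl]-2-(4-bromo-2,6-dimethoxyphenoxy)-3-hydroxypropyl acetate | COc1cc(Br)cc(OC)c1O[C@H](COC(C)=O)[C@@H](O)c1ccc(OCc2ccccc2)cc1
F3 | step 10 | 4-{[(4R,5S)-4-[4-(benzyloxy)phenyl]-2,2-dimethyl-1,3-dioxan-5-yl]oxy}-3,5-dimethoxybenzaldehyde | COc1cc(C=O)cc(OC)c1O[C@H]1COC(C)(C)O[C@@H]1c1ccc(OCc2ccccc2)cc1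
F4 | step 10 | (2E)-1-[2,4-bis(benzyloxy)-6-hydroxyphenyl]-3-(4-{[(4R,5S)-4-[4-(benzyloxy)phenyl]-2,2-dimethyl-1,3-dioxan-5-yl]oxy}-3,5-dimethoxyphenyl)prop-2-en-1-one | COc1cc(/C=C/C(=O)c2c(O)cc(OCc3ccccc3)cc2OCc2ccccc2)cc(OC)c1O[C@H]1COC(C)(C)O[C@@H]1c1ccc(OCc2ccccc2)cc1
F5 | step 3 | racemic ethyl 3-[4-(benzyloxy)phenyl]-2-bromo-3-oxopropanoate | CCOC(=O)C(Br)C(=O)c1ccc(OCc2ccccc2)cc1
F0 | step 12 | none | none
A1 | alternative 1 | 3,5-bis(benzyloxy)-2-(trimethylsilyl)phenyl trifluoromethanesulfonate | C[Si](C)(C)c1c(OS(=O)(=O)C(F)(F)F)cc(OCc2ccccc2)cc1OCc1ccccc1
A2 | alternative 1 | 3-(4-{[(4R,5S)-4-[4-(benzyloxy)phenyl]-2,2-dimethyl-1,3-dioxan-5-yl]oxy}-3,5-dimethoxyphenyl)prop-2-ynoic acid | COc1cc(C#CC(=O)O)cc(OC)c1O[C@H]1COC(C)(C)O[C@@H]1c1ccc(OCc2ccccc2)cc1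
A3 | alternative 1 | 5,7-bis(benzyloxy)-2-(4-{[(4R,5S)-4-[4-(benzyloxy)phenyl]-2,2-dimethyl-1,3-dioxan-5-yl]oxy}-3,5-dimethoxyphenyl)-4H-chromen-4-one (identical with 15) | COc1cc(-c2cc(=O)c3c(OCc4ccccc4)cc(OCc4ccccc4)cc3o2)cc(OC)c1O[C@H]1COC(C)(C)O[C@@H]1c1ccc(OCc2ccccc2)cc1
A4 | alternative 2 | 2-(4-{[(1E,3R)-3-({4-[tri(propan-2-yl)silyloxy]phenyl}methoxy)but-1-en-1-yl]oxy}-3,5-dimethoxyphenyl)-1,3-dioxolane | C[C@@H](OCc1ccc(O[Si](C(C)C)(C(C)C)C(C)C)cc1)/C=C/Oc1c(OC)cc(C2OCCO2)cc1OC
A5 | alternative 2 | (1R,2S,3E)-2-[4-(1,3-dioxolan-2-yl)-2,6-dimethoxyphenoxy]-1-(4-{[tri(propan-2-yl)silyl]oxy}phenyl)pent-3-en-1-ol | COc1cc(C2OCCO2)cc(OC)c1O[C@@H](/C=C/C)[C@H](O)c1ccc(O[Si](C(C)C)(C(C)C)C(C)C)cc1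
A6 | alternative 3 | (2R)-2-[4-(benzyloxy)phenyl]-2-{[tri(propan-2-yl)silyl]oxy}acetaldehyde | O=C[C@H](O[Si](C(C)C)(C(C)C)C(C)C)c1ccc(OCc2ccccc2)cc1
A7 | alternative 3 | (benzyloxy)methyllithium | [Li]COCc1ccccc1
A8 | alternative 3 | (1R,2S)-3-(benzyloxy)-1-[4-(benzyloxy)phenyl]-1-{[tri(propan-2-yl)silyl]oxy}propan-2-ol | O[C@@H](COCc1ccccc1)[C@H](O[Si](C(C)C)(C(C)C)C(C)C)c1ccc(OCc2ccccc2)cc1
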